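**Retrosynthetic overview**
1. Target 13 is (12Z)-6α-acetoxylabda-12,14-diene-7β,8α-diol (5S,6R,7S,8S,9R,10S; trans-decalin, all three ring-B oxygens equatorial). The vinyl group is cut off last, by Stille coupling on the (Z)-enol triflate 11.
2. The ring-B oxygens of 11 are built from the exocyclic alkene of 5. C7 comes from allylic oxidation, C6 from α′-acetoxylation of the enone, C8 from H-atom transfer/O2 capture, and the 7-OH from hydride.
3. 5 comes from a β-eliminative opening of the dihydropyran of sclareol oxide 2. This one step releases both the Z-enolate (O cis to C11) and the 8(17)-alkene.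
4. 2 comes from a single proton-initiated polyene cyclisation of acyclic farnesylacetone 1, with the ketone oxygen standing in for the water that quenches the C8 cation in nature.
5. Ring order within that cascade: ring A (C4–C5), ring B (C9–C10), then ring C (C8–O), which is a temporary template for the 12Z geometry.

Assumption: the all-E isomer of farnesylacetone is bought. Labdane numbering is used for every compound.

**Step 1**
Reactants: 1 (5E,9E)-farnesylacetone
Product: 2 sclareol oxide, 8α,13-epoxy-14,15-dinorlabd-12-ene (5α-H, 9α-H, 10β-CH3, 8β-CH3)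
Conditions: squalene–hopene cyclase of Alicyclobacillus acidocaldarius (E. coli whole cells), citrate buffer pH 6.0, SDS, 37 °C; heptane extraction
Reagents that add atoms: none
Why: This is a known enzymatic Brønsted-acid polyene cyclisation (cation–olefin cascade) in which the active-site aspartic acid protonates C3 of the all-chair chain, rings A and B close by anti additions across the two E-alkenes, the ketone oxygen takes the C8 cation from the α face and H12 is lost, so that C5, C9, C10 (and for now C8) are set in the normal labdane series and the in-ring C12=C13 bond is locked with O cis to C11.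

**Step 2**
Reactants: 2 sclareol oxide
Product: 3 (12Z)-13-(trimethylsilyloxy)-14,15-dinorlabda-8(17),12-diene
Conditions: TMSOTf (1.5 equiv), 2,6-lutidine (3 equiv), CH2Cl2, −40 to 0 °C; pentane, cold aq NaHCO3
Reagents that add atoms: trimethylsilyl triflate C[Si](C)(C)OS(=O)(=O)C(F)(F)F
Why: Proposed new method: O-silylation of the enol-ether oxygen turns the tertiary C8–O bond into a leaving group (a neutral silyl enol ether), and because this equatorial bond is antiperiplanar only to the C17–H bonds the hindered base takes a methyl proton to give the 8(17)-alkene while the untouched C12=C13 bond keeps O cis to C11 (Z); the closest known reaction type is the TMSOTf/2,6-lutidine β-elimination cleavage of tert-butyl ethers, esters and carbamates, and the C8 centre given up here is rebuilt in step 6.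

**Step 3**
Reactants: 3 (12Z)-13-(trimethylsilyloxy)-14,15-dinorlabda-8(17),12-diene
Product: 5 (12Z)-14,15-dinorlabda-8(17),12-dien-13-yl trifluoromethanesulfonate, via lithium Z-enolate 4 (not isolated)
Conditions: MeLi (1.05 equiv), THF, 0 °C; then PhNTf2 (1.1 equiv), −78 °C to rt
Reagents that add atoms: N-phenylbis(trifluoromethanesulfonimide) O=S(=O)(N(c1ccccc1)S(=O)(=O)C(F)(F)F)C(F)(F)F; methyllithium [Li]C (supplies the lithium of 4 only)
Why: Stork-type cleavage of a silyl enol ether gives the regio- and stereodefined lithium enolate, and its O-triflation takes place without any proton source, so position and Z geometry of the double bond are carried over unchanged.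

**Step 4**
Reactants: 5 (12Z)-14,15-dinorlabda-8(17),12-dien-13-yl trifluoromethanesulfonate
Product: 7 (12Z)-7-oxo-14,15-dinorlabda-8(17),12-dien-13-yl trifluoromethanesulfonate, via 7α-alcohol 6 (not isolated)
Conditions: SeO2 (0.3 equiv), t-BuOOH (2.5 equiv), CH2Cl2, 0 °C to rt; Na2SO3 wash; crude, Dess–Martin periodinane (1.3 equiv), CH2Cl2, rt
Reagents that add atoms: tert-butyl hydroperoxide CC(C)(C)OO (terminal oxygen source); selenium dioxide O=[Se]=O (oxygen carrier)
Why: Riley allylic oxidation (ene reaction then [2,3]-shift) attacks the electron-rich 8(17)-alkene at the C7 methylene rather than the C9 methine or the electron-poor triflate alkene, and Dess–Martin oxidation removes the transient carbinol centre to give the α-methylene ketone.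

**Step 5**
Reactants: 7 (12Z)-7-oxo-14,15-dinorlabda-8(17),12-dien-13-yl trifluoromethanesulfonate
Product: 8 (12Z)-6α-acetoxy-7-oxo-14,15-dinorlabda-8(17),12-dien-13-yl trifluoromethanesulfonate
Conditions: Mn(OAc)3·2H2O (4 equiv), benzene, reflux (Dean–Stark)
Reagents that add atoms: manganese triacetate CC(=O)[O-].CC(=O)[O-].CC(=O)[O-].[Mn+3]
Why: This is the known α′-acetoxylation of enones with Mn(OAc)3, in which the manganese enolate toward C6 (the only enolisable site) receives acetate on the α face because the β face is closed by the axial methyls on C4 and C10, giving the equatorial 6α-acetate (6R) without any strong base that could eliminate the triflate.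

**Step 6**
Reactants: 8 (12Z)-6α-acetoxy-7-oxo-14,15-dinorlabda-8(17),12-dien-13-yl trifluoromethanesulfonate
Product: 10 (12Z)-6α-acetoxy-8α-hydroxy-7-oxo-14,15-dinorlabd-12-en-13-yl trifluoromethanesulfonate, via 8α-hydroperoxide 9 (not isolated)
Conditions: Mn(dpm)3 [tris(2,2,6,6-tetramethylheptane-3,5-dionato)manganese] (10 mol %), PhSiH3 (2 equiv), O2 (1 atm), i-PrOH/CH2Cl2, 0 °C; then P(OEt)3 (1.5 equiv)
Reagents that add atoms: dioxygen O=O
Why: In this Mukaiyama-type reductive α-hydroxylation of an enone (metal-hydride hydrogen-atom transfer, then O2 capture) the hydrogen atom adds to the unhindered C17 terminus and the planar C8 α-keto radical takes O2 from the α face opposite the axial C10 methyl (the same bias as for electrophiles at C2 of 3-oxo-5α-steroids), which gives 8α-OH/8β-CH3 (8S) after phosphite reduction.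

**Step 7**
Reactants: 10 (12Z)-6α-acetoxy-8α-hydroxy-7-oxo-14,15-dinorlabd-12-en-13-yl trifluoromethanesulfonate
Product: 11 (12Z)-6α-acetoxy-7β,8α-dihydroxy-14,15-dinorlabd-12-en-13-yl trifluoromethanesulfonate
Conditions: NaBH4 (1.5 equiv), CeCl3·7H2O (1.2 equiv), MeOH/THF, −78 to −40 °C; AcOH quench
Reagents that add atoms: none
Why: In this Luche-type borohydride reduction hydride arrives axially from the open α face (the β side is blocked by the axial 8β-methyl) and gives the equatorial 7β-alcohol (7S), while the cold, nearly neutral medium suppresses 6→7 acetyl migration.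

**Step 8**
Reactants: 11 (12Z)-6α-acetoxy-7β,8α-dihydroxy-14,15-dinorlabd-12-en-13-yl trifluoromethanesulfonate; 12 tributyl(vinyl)stannane
Product: 13 (12Z)-6α-acetoxylabda-12,14-diene-7β,8α-diol (target)
Conditions: Pd(PPh3)4 (5 mol %), LiCl (3 equiv), THF, 60 °C; aq KF work-up
Reagents that add atoms: tributyl(vinyl)stannane (12) C=C[Sn](CCCC)(CCCC)CCCC
Why: Stille coupling of an enol triflate proceeds with retention in oxidative addition to zerovalent palladium and in reductive elimination, so vinyl takes the place of OTf cis to C11 (12Z), and the neutral conditions leave the acetate and both free hydroxyls alone.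

**Compound list**
1 | (5E,9E)-6,10,14-trimethylpentadeca-5,9,13-trien-2-one (farnesylacetone) | CC(C)=CCC/C(C)=C/CC/C(C)=C/CCC(C)=O | starting material
2 | sclareol oxide, 8α,13-epoxy-14,15-dinorlabd-12-ene | CC1=CC[C@H]2[C@](C)(O1)CC[C@H]3C(C)(C)CCC[C@@]32C | intermediate
3 | (12Z)-13-(trimethylsilyloxy)-14,15-dinorlabda-8(17),12-diene | C/C(O[Si](C)(C)C)=C/C[C@H]1C(=C)CC[C@H]2C(C)(C)CCC[C@@]21C | intermediate
4 | lithium (12Z)-14,15-dinorlabda-8(17),12-dien-13-olate | C/C([O-])=C/C[C@H]1C(=C)CC[C@H]2C(C)(C)CCC[C@@]21C.[Li+] | intermediate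
5 | (12Z)-14,15-dinorlabda-8(17),12-dien-13-yl triflate | C/C(OS(=O)(=O)C(F)(F)F)=C/C[C@H]1C(=C)CC[C@H]2C(C)(C)CCC[C@@]21C | intermediate
6 | (12Z)-7α-hydroxy-14,15-dinorlabda-8(17),12-dien-13-yl triflate | C/C(OS(=O)(=O)C(F)(F)F)=C/C[C@H]1C(=C)[C@H](O)C[C@H]2C(C)(C)CCC[C@@]21C | intermediate
7 | (12Z)-7-oxo-14,15-dinorlabda-8(17),12-dien-13-yl triflate | C/C(OS(=O)(=O)C(F)(F)F)=C/C[C@H]1C(=C)C(=O)C[C@H]2C(C)(C)CCC[C@@]21C | intermediate
8 | (12Z)-6α-acetoxy-7-oxo-14,15-dinorlabda-8(17),12-dien-13-yl triflate | C/C(OS(=O)(=O)C(F)(F)F)=C/C[C@H]1C(=C)C(=O)[C@H](OC(C)=O)[C@H]2C(C)(C)CCC[C@@]21C | intermediate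
9 | (12Z)-6α-acetoxy-8α-hydroperoxy-7-oxo-14,15-dinorlabd-12-en-13-yl triflate | C/C(OS(=O)(=O)C(F)(F)F)=C/C[C@H]1[C@](C)(OO)C(=O)[C@H](OC(C)=O)[C@H]2C(C)(C)CCC[C@@]21C | intermediate
10 | (12Z)-6α-acetoxy-8α-hydroxy-7-oxo-14,15-dinorlabd-12-en-13-yl triflate | C/C(OS(=O)(=O)C(F)(F)F)=C/C[C@H]1[C@](C)(O)C(=O)[C@H](OC(C)=O)[C@H]2C(C)(C)CCC[C@@]21C | intermediate
11 | (12Z)-6α-acetoxy-7β,8α-dihydroxy-14,15-dinorlabd-12-en-13-yl triflate | C/C(OS(=O)(=O)C(F)(F)F)=C/C[C@H]1[C@](C)(O)[C@@H](O)[C@H](OC(C)=O)[C@H]2C(C)(C)CCC[C@@]21C | intermediate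
12 | tributyl(vinyl)stannane | C=C[Sn](CCCC)(CCCC)CCCC | starting material
13 | (12Z)-6α-acetoxylabda-12,14-diene-7β,8α-diol (5S,6R,7S,8S,9R,10S) | C=C/C(C)=C\C[C@H]1[C@](C)(O)[C@@H](O)[C@H](OC(C)=O)[C@H]2C(C)(C)CCC[C@@]21C | target

**Total step count:** 8. **Longest linear sequence:** 8 (1 → 13).

**Steps most likely to fail**

*Step 2.* The opening may not occur, or it may give the endocyclic alkene.
- This fallback sets out from 2 and comes back at 13. It gives up the triflate relay and rebuilds the pyran later as the handle for a nickel-catalysed ring-opening vinylation.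
- 2 is hydrolysed (0.1 M HCl, THF) to 8α-hydroxy-14,15-dinorlabdan-13-one F1 and dehydrated with SOCl2/pyridine to 14,15-dinorlabd-8(17)-en-13-one F2.
- F2 is oxidised as in step 4 to 14,15-dinorlabd-8(17)-ene-7,13-dione F3 and hydroxylated as in step 6 to 8α-hydroxy-14,15-dinorlabdane-7,13-dione F4.
- PPTS in refluxing toluene closes F4 to 7-oxosclareol oxide F5.
- The C7 ketone is masked in the flask as its lithium enolate (LiHMDS). NiCl2(PCy3)2 with vinylmagnesium bromide then cleaves the C13–O bond with retention, a Wenkert-type coupling through zerovalent nickel, to give 7-oxo-cis-abienol F6.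
- KHMDS and 2-(phenylsulfonyl)-3-phenyloxaziridine give the 6α-hydroxy ketone F7, and Ac2O/pyridine/DMAP gives the 6α-acetoxy ketone F8.
- The reduction of step 7 then delivers 13.

*Step 5.* The α-methylene ketone may polymerise or take up radicals under Mn(OAc)3.
- This fallback sets out from 7 and comes back at 8. It replaces manganese enolate chemistry by electrophilic oxidation of a silyl dienol ether.
- TMSOTf/Et3N converts 7 into the 7-(trimethylsilyloxy)-6,8(17)-diene F9.
- Rubottom oxidation (dimethyldioxirane, acetone, −40 °C, then citric acid/MeOH) on the open α face gives the 6α-hydroxy enone F10.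
- Ac2O/pyridine/DMAP gives 8.

*Step 6.* The O2 capture may occur on the wrong face, or the hydrogen-atom transfer may touch other sites.
- This fallback sets out from 8 and comes back at 10. It replaces the radical step by a closed-shell sequence.
- RhCl(PPh3)3-catalysed 1,4-hydrosilylation with Et3SiH gives the tetrasubstituted 7-(triethylsilyloxy)-7-ene F11.
- Epoxidation with dimethyldioxirane from the α face, followed by citric acid/MeOH, gives 10.

**Further compounds**
F1 | step 2 | 8α-hydroxy-14,15-dinorlabdan-13-one | CC(=O)CC[C@H]1[C@](C)(O)CC[C@H]2C(C)(C)CCC[C@@]21C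
F2 | step 2 | 14,15-dinorlabd-8(17)-en-13-one | CC(=O)CC[C@H]1C(=C)CC[C@H]2C(C)(C)CCC[C@@]21C
F3 | step 2 | 14,15-dinorlabd-8(17)-ene-7,13-dione | CC(=O)CC[C@H]1C(=C)C(=O)C[C@H]2C(C)(C)CCC[C@@]21C
F4 | step 2 | 8α-hydroxy-14,15-dinorlabdane-7,13-dione | CC(=O)CC[C@H]1[C@](C)(O)C(=O)C[C@H]2C(C)(C)CCC[C@@]21C
F5 | step 2 | 7-oxosclareol oxide, 8α,13-epoxy-14,15-dinorlabd-12-en-7-one | CC1=CC[C@H]2[C@](C)(O1)C(=O)C[C@H]3C(C)(C)CCC[C@@]32C
F6 | step 2 | 7-oxo-cis-abienol, (12Z)-8α-hydroxylabda-12,14-dien-7-one | C=C/C(C)=C\C[C@H]1[C@](C)(O)C(=O)C[C@H]2C(C)(C)CCC[C@@]21C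
F7 | step 2 | (12Z)-6α,8α-dihydroxylabda-12,14-dien-7-one | C=C/C(C)=C\C[C@H]1[C@](C)(O)C(=O)[C@H](O)[C@H]2C(C)(C)CCC[C@@]21C
F8 | step 2 | (12Z)-6α-acetoxy-8α-hydroxylabda-12,14-dien-7-one | C=C/C(C)=C\C[C@H]1[C@](C)(O)C(=O)[C@H](OC(C)=O)[C@H]2C(C)(C)CCC[C@@]21C
F9 | step 5 | (12Z)-7-(trimethylsilyloxy)-14,15-dinorlabda-6,8(17),12-trien-13-yl triflate | C/C(OS(=O)(=O)C(F)(F)F)=C/C[C@H]1C(=C)C(O[Si](C)(C)C)=C[C@H]2C(C)(C)CCC[C@@]21C
F10 | step 5 | (12Z)-6α-hydroxy-7-oxo-14,15-dinorlabda-8(17),12-dien-13-yl triflate | C/C(OS(=O)(=O)C(F)(F)F)=C/C[C@H]1C(=C)C(=O)[C@H](O)[C@H]2C(C)(C)CCC[C@@]21C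
F11 | step 6 | (12Z)-6α-acetoxy-7-(triethylsilyloxy)-14,15-dinorlabda-7,12-dien-13-yl triflate | C/C(OS(=O)(=O)C(F)(F)F)=C/C[C@H]1C(C)=C(O[Si](CC)(CC)CC)[C@H](OC(C)=O)[C@H]2C(C)(C)CCC[C@@]21C
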